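**Retrosynthetic overview**
- Target 22 is an achiral diaryl ether. Cutting the two prenyl O-C bonds gives triol 20, which comes from the protected diaryl ether 18.
- Feature used: ring A, numbered from the ester carbon, carries CO2Me (C1), OAr (C2), H (C3), CH3 (C4), H (C5) and O (C6). C1, C6, C5 and C4 are C3, C4, C5 and C6 of a 4-oxy-6-methyl-2-pyrone-3-carboxylate; C2 and C3 are the two carbons of an aryloxyacetylene.
- Key disconnection: ring A bonds C1-C2 and C3-C4, by inverse-electron-demand Diels-Alder reaction of pyrone 5 with the ring B ethynyl ether 16, then loss of CO2. The diaryl ether oxygen is the ring B phenol oxygen and is never made by aryl coupling.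
- Pyrone 5 comes from dimethyl malonate and diketene, with O4 carried as a pivalate so the diene stays electron-poor. Ynol ether 16 comes from phenol 11 and trichloroethylene, and 11 comes from 2-hydroxy-5-methoxybenzaldehyde by oxygenation of its free ortho position.
- Ring order: ring B is bought, the pyrone ring is built second, and ring A is formed last from the pyrone.

Key step: step 10

Remark: the target has no stereocentre and no double bond with E/Z isomerism, so its SMILES needs no stereo descriptor. Bicycle 17 is racemic and its bridgehead centres vanish in the same step.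

**Route**

Step 1
Reactants: 1 dimethyl malonate; 2 diketene (4-methylideneoxetan-2-one)
Product: 4 methyl 4-hydroxy-6-methyl-2-oxo-2H-pyran-3-carboxylate, via dimethyl acetoacetylmalonate 3 (not isolated)
Conditions: NaH, THF, 0 °C; 2, 0 °C to rt; 1 M HCl; crude in PhMe, reflux
Reagents that add atoms: none
Why: Sodium dimethyl malonate opens diketene at the acyl carbon (C-acylation of a malonate enolate) and the enol oxygen of the new methyl ketone then closes on one malonate ester with loss of methanol (lactonisation), the classical route to 3-alkoxycarbonyl-4-hydroxy-6-methyl-2-pyrones; an anionic acylation in the cold is preferred to a thermal acetylketene source, which neutral malonate would not intercept before the ketene dimerises.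

Step 2
Reactants: 4 methyl 4-hydroxy-6-methyl-2-oxo-2H-pyran-3-carboxylate
Product: 5 methyl 6-methyl-2-oxo-4-(pivaloyloxy)-2H-pyran-3-carboxylate
Conditions: PivCl, Et3N, CH2Cl2, 0 °C
Reagents that add atoms: pivaloyl chloride, CC(C)(C)C(=O)Cl
Why: O-acylation of the acidic 4-hydroxy-2-pyrone (enol ester formation) can only end at O4 because C3 is blocked by the ester, and the bulky pivaloyl group should survive work-up while drawing the oxygen lone pair away from the diene.

Step 3
Reactants: 6 2-hydroxy-5-methoxybenzaldehyde
Product: 7 3-bromo-2-hydroxy-5-methoxybenzaldehyde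
Conditions: Br2, NaOAc, AcOH, rt
Reagents that add atoms: bromine, BrBr
Why: Electrophilic aromatic bromination is directed by the free phenol to its only open ortho position (C3, since the para position carries OMe), with NaOAc buffering the HBr.

Step 4
Reactants: 7 3-bromo-2-hydroxy-5-methoxybenzaldehyde
Product: 8 2,3-dihydroxy-5-methoxybenzaldehyde
Conditions: NaOH (aq), Cu powder (cat.), reflux, N2; then HCl (aq)
Reagents that add atoms: sodium hydroxide, [Na+].[OH-]
Why: Copper-catalysed hydroxylation of an ortho-bromophenoxide (Ullmann-type C-O bond formation, the reaction that turns 5-halovanillins into 5-hydroxyvanillin) should replace Br by OH, while the phenoxide shields the aldehyde from Cannizzaro disproportionation and the inert atmosphere shields the catechol from autoxidation.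

Step 5
Reactants: 8 2,3-dihydroxy-5-methoxybenzaldehyde
Product: 9 2-hydroxy-5-methoxy-3-(methoxymethoxy)benzaldehyde
Conditions: NaH (2.1 equiv), DMF, 0 °C; MOMCl (1.0 equiv), 0 °C to rt; NH4Cl (aq)
Reagents that add atoms: chloromethyl methyl ether (MOMCl), COCCl
Why: In the catecholate dianion the C3 phenoxide is not conjugated with the formyl group and is more nucleophilic than the C2 phenoxide (a vinylogous carboxylate), so one equivalent of MOMCl should alkylate O3 only (regioselective Williamson mono-alkylation of a catechol dianion).

Step 6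
Reactants: 9 2-hydroxy-5-methoxy-3-(methoxymethoxy)benzaldehyde
Product: 10 2-(hydroxymethyl)-4-methoxy-6-(methoxymethoxy)phenol
Conditions: NaBH4, MeOH, 0 °C
Reagents that add atoms: none
Why: Borohydride reduction of the aryl aldehyde gives the benzylic alcohol and leaves the MOM acetal and the aryl ethers untouched.

Step 7
Reactants: 10 2-(hydroxymethyl)-4-methoxy-6-(methoxymethoxy)phenol
Product: 11 2-({[tert-butyl(dimethyl)silyl]oxy}methyl)-4-methoxy-6-(methoxymethoxy)phenol
Conditions: TBSCl (1.05 equiv), imidazole, CH2Cl2, 0 °C
Reagents that add atoms: tert-butyldimethylsilyl chloride (TBSCl), CC(C)(C)[Si](C)(C)Cl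
Why: Chemoselective silylation, since the unhindered primary benzylic alcohol should take up one equivalent of TBSCl faster than a phenol flanked by two ortho substituents, as in the selective silylation of salicyl alcohols.

Step 8
Reactants: 11 2-({[tert-butyl(dimethyl)silyl]oxy}methyl)-4-methoxy-6-(methoxymethoxy)phenol; 12 trichloroethylene
Product: 13 tert-butyl({2-[(E)-1,2-dichloroethenyl]oxy-5-methoxy-3-(methoxymethoxy)phenyl}methoxy)dimethylsilane
Conditions: 12, K2CO3, DMF, 70 °C
Reagents that add atoms: trichloroethylene (compound 12), ClC=C(Cl)Cl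
Why: Carbonate dehydrochlorinates trichloroethylene to dichloroacetylene and the phenoxide adds to it in an anti sense (nucleophilic addition to a haloalkyne), which sets the E geometry of the 1,2-dichlorovinyl ether, while the silyl ether and MOM acetal tolerate K2CO3.

Step 9
Reactants: 13 tert-butyl({2-[(E)-1,2-dichloroethenyl]oxy-5-methoxy-3-(methoxymethoxy)phenyl}methoxy)dimethylsilane
Product: 16 tert-butyl{[2-(ethynyloxy)-5-methoxy-3-(methoxymethoxy)phenyl]methoxy}dimethylsilane, via chloroethynyl ether 14 (not isolated), via lithium acetylide 15 (not isolated)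
Conditions: n-BuLi (2.3 equiv), THF, -78 to -40 °C; H2O, -78 °C; quick filtration through Et3N-washed silica
Reagents that add atoms: none
Why: Two equivalents of n-BuLi effect dehydrochlorination to the chloroalkynyl ether and then chlorine-lithium exchange (the standard dichlorovinyl ether route to ynol ethers), protonation of the acetylide gives the terminal alkyne, and any ring lithiation next to OMOM is erased by the same proton quench.

Step 10
Reactants: 5 methyl 6-methyl-2-oxo-4-(pivaloyloxy)-2H-pyran-3-carboxylate; 16 tert-butyl{[2-(ethynyloxy)-5-methoxy-3-(methoxymethoxy)phenyl]methoxy}dimethylsilane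
Product: 18 methyl 2-[2-({[tert-butyl(dimethyl)silyl]oxy}methyl)-4-methoxy-6-(methoxymethoxy)phenoxy]-4-methyl-6-(pivaloyloxy)benzoate, via bridged lactone 17 (not isolated)
Conditions: 5 (2 equiv), BHT (cat.), PhCl, reflux (132 °C), Ar; 16 added by syringe pump
Reagents that add atoms: none
Why: The C3 ester, the lactone carbonyl and the only weakly donating 4-pivaloyloxy group make 5 an electron-poor diene and the oxygen-polarised alkyne 16 is its electron-rich partner, so an asynchronous inverse-electron-demand Diels-Alder reaction is expected in which the nucleophilic CH terminus of 16 bonds first to the electrophilic pyrone C6 and the aryloxy-bearing carbon then closes on C3. Ring A is thus closed by an intermolecular [4+2] cycloaddition across pyrone C3 and C6 (new ring A bonds C1-C2 and C3-C4), giving the 2-oxabicyclo[2.2.2]octadienone 17. Because the dienophile is an alkyne, 17 is already at the arene oxidation level and should lose CO2 by retro-[4+2] at the reaction temperature, so no elimination or oxidation is needed. The closest known reaction type is the cycloaddition of 3-alkoxycarbonyl-2-pyrones with ketene acetals, ynamines and alkoxyalkynes, which delivers 2-hetero-substituted benzoates with this same orientation. No stereocentre survives, since the two bridgeheads of racemic 17 become sp2 carbons. The step needs regioselectivity (aryloxy ortho, not meta, to the ester), secured by the matched polarisation and by the unsubstituted alkyne terminus meeting the methyl-bearing C6, and chemoselectivity against self-reaction of 16, secured by slow addition into excess 5; an alkoxy group on O4 would push electron density into the diene, which is why an acyl group is used there.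

Step 11
Reactants: 18 methyl 2-[2-({[tert-butyl(dimethyl)silyl]oxy}methyl)-4-methoxy-6-(methoxymethoxy)phenoxy]-4-methyl-6-(pivaloyloxy)benzoate
Product: 20 methyl 2-hydroxy-6-[2-hydroxy-6-(hydroxymethyl)-4-methoxyphenoxy]-4-methylbenzoate, via phenol 19 (not isolated)
Conditions: NaOMe (1.2 equiv), MeOH, rt; then HCl in MeOH (about 1 M), rt to 40 °C
Reagents that add atoms: none
Why: Methoxide transesterifies the activated aryl pivalate while the hindered methyl benzoate can only exchange degenerately, and acid methanolysis then cleaves the MOM acetal and the primary silyl ether; base comes before acid so that no phenoxide ever sits next to the diaryl ether oxygen on ring B, and the benzylic alcohol, whose cation would be supported only by the ortho aryloxy group, should not ionise.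

Step 12
Reactants: 20 methyl 2-hydroxy-6-[2-hydroxy-6-(hydroxymethyl)-4-methoxyphenoxy]-4-methylbenzoate; 21 prenyl bromide (1-bromo-3-methylbut-2-ene)
Product: 22 methyl 2-[2-(hydroxymethyl)-4-methoxy-6-(3-methylbut-2-enyloxy)phenoxy]-4-methyl-6-(3-methylbut-2-enyloxy)benzoate (target)
Conditions: 21 (2.4 equiv), K2CO3 (3 equiv), DMF, rt
Reagents that add atoms: prenyl bromide (compound 21), CC(C)=CCBr
Why: Williamson etherification, in which K2CO3 deprotonates only the two phenols and not the benzylic alcohol, and the reactive allylic bromide should trap both phenoxides by SN2 displacement at room temperature.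

**Compound list**
1 | dimethyl malonate | COC(=O)CC(=O)OC | starting material
2 | diketene (4-methylideneoxetan-2-one) | C=C1CC(=O)O1 | starting material
3 | dimethyl 2-(3-oxobutanoyl)propanedioate (not isolated) | CC(=O)CC(=O)C(C(=O)OC)C(=O)OC | intermediate
4 | methyl 4-hydroxy-6-methyl-2-oxo-2H-pyran-3-carboxylate | COC(=O)c1c(O)cc(C)oc1=O | intermediate
5 | methyl 6-methyl-2-oxo-4-(pivaloyloxy)-2H-pyran-3-carboxylate | COC(=O)c1c(OC(=O)C(C)(C)C)cc(C)oc1=O | intermediate
6 | 2-hydroxy-5-methoxybenzaldehyde | COc1ccc(O)c(C=O)c1 | starting material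
7 | 3-bromo-2-hydroxy-5-methoxybenzaldehyde | COc1cc(Br)c(O)c(C=O)c1 | intermediate
8 | 2,3-dihydroxy-5-methoxybenzaldehyde | COc1cc(O)c(O)c(C=O)c1 | intermediate
9 | 2-hydroxy-5-methoxy-3-(methoxymethoxy)benzaldehyde | COCOc1cc(OC)cc(C=O)c1O | intermediate
10 | 2-(hydroxymethyl)-4-methoxy-6-(methoxymethoxy)phenol | COCOc1cc(OC)cc(CO)c1O | intermediate
11 | 2-({[tert-butyl(dimethyl)silyl]oxy}methyl)-4-methoxy-6-(methoxymethoxy)phenol | COCOc1cc(OC)cc(CO[Si](C)(C)C(C)(C)C)c1O | intermediate
12 | trichloroethylene | ClC=C(Cl)Cl | starting material
13 | tert-butyl({2-[(E)-1,2-dichloroethenyl]oxy-5-methoxy-3-(methoxymethoxy)phenyl}methoxy)dimethylsilane | COCOc1cc(OC)cc(CO[Si](C)(C)C(C)(C)C)c1O/C(Cl)=C\Cl | intermediate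
14 | tert-butyl({2-[(chloroethynyl)oxy]-5-methoxy-3-(methoxymethoxy)phenyl}methoxy)dimethylsilane (not isolated) | COCOc1cc(OC)cc(CO[Si](C)(C)C(C)(C)C)c1OC#CCl | intermediate
15 | lithium acetylide of 16 (not isolated) | COCOc1cc(OC)cc(CO[Si](C)(C)C(C)(C)C)c1OC#C[Li] | intermediate
16 | tert-butyl{[2-(ethynyloxy)-5-methoxy-3-(methoxymethoxy)phenyl]methoxy}dimethylsilane | C#COc1c(CO[Si](C)(C)C(C)(C)C)cc(OC)cc1OCOC | intermediate
17 | methyl 8-aryloxy-1-methyl-3-oxo-5-(pivaloyloxy)-2-oxabicyclo[2.2.2]octa-5,7-diene-4-carboxylate, aryl = protected ring B, racemic (not isolated) | CC12C=C(OC(=O)C(C)(C)C)C(C(=O)OC)(C(=O)O1)C(Oc3c(CO[Si](C)(C)C(C)(C)C)cc(OC)cc3OCOC)=C2 | intermediate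
18 | methyl 2-[2-({[tert-butyl(dimethyl)silyl]oxy}methyl)-4-methoxy-6-(methoxymethoxy)phenoxy]-4-methyl-6-(pivaloyloxy)benzoate | COC(=O)c1c(OC(=O)C(C)(C)C)cc(C)cc1Oc1c(CO[Si](C)(C)C(C)(C)C)cc(OC)cc1OCOC | intermediate
19 | methyl 2-[2-({[tert-butyl(dimethyl)silyl]oxy}methyl)-4-methoxy-6-(methoxymethoxy)phenoxy]-6-hydroxy-4-methylbenzoate (not isolated) | COC(=O)c1c(O)cc(C)cc1Oc1c(CO[Si](C)(C)C(C)(C)C)cc(OC)cc1OCOC | intermediate
20 | methyl 2-hydroxy-6-[2-hydroxy-6-(hydroxymethyl)-4-methoxyphenoxy]-4-methylbenzoate | COC(=O)c1c(O)cc(C)cc1Oc1c(CO)cc(OC)cc1O | intermediate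
21 | prenyl bromide (1-bromo-3-methylbut-2-ene) | CC(C)=CCBr | starting material
22 | methyl 2-[2-(hydroxymethyl)-4-methoxy-6-(3-methylbut-2-enyloxy)phenoxy]-4-methyl-6-(3-methylbut-2-enyloxy)benzoate | COC(=O)c1c(OCC=C(C)C)cc(C)cc1Oc1c(CO)cc(OC)cc1OCC=C(C)C | target

**Step count**
- Total step count: 12 (2 to pyrone 5, 7 to ynol ether 16, 3 after convergence).
- Longest linear sequence: 10 steps (6 to 22, steps 3 to 12).

**Steps most likely to fail**

Step 10.
- The cycloaddition may be slower than thermal self-condensation of the ynol ether. Closure at pyrone C3 presses the ester-bearing carbon against a 2,6-disubstituted aryloxy group.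
- Conjugate attack of the alkyne at pyrone C4 with expulsion of pivalate may also compete.
- The fallback gives up ring construction and makes the diaryl ether C-O bond by an Ullmann-type coupling onto a preformed ring A. It sets out from phenol 11 and comes back at triol 20.
- Commercial 3-bromo-5-methylphenol is protected (MOMCl, i-Pr2NEt, CH2Cl2) as 1-bromo-3-(methoxymethoxy)-5-methylbenzene F1.
- F1 is deprotonated by LDA at -78 °C at the position flanked by Br and OMOM (directed ortho-metalation) and quenched with methyl chloroformate. This gives methyl 2-bromo-6-(methoxymethoxy)-4-methylbenzoate F2.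
- Coupling of 11 with F2 (CuI, picolinic acid, K3PO4, DMSO, 100 °C) is helped by the ortho ester of F2. It should give methyl 2-[2-({[tert-butyl(dimethyl)silyl]oxy}methyl)-4-methoxy-6-(methoxymethoxy)phenoxy]-6-(methoxymethoxy)-4-methylbenzoate F3.
- Methanolic HCl, as in the second stage of step 11, removes both MOM groups and the silyl group from F3 to give 20.

Step 9.
- The terminal ynol ether may be lost by hydration or oligomerisation during quench, concentration and chromatography.
- The fallback masks the alkyne terminus as a C-silyl group. It sets out from 13 and comes back at 16.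
- The lithium acetylide 15 is generated as in step 9 but trapped with TMSCl instead of a proton. This gives tert-butyl{[5-methoxy-3-(methoxymethoxy)-2-{[(trimethylsilyl)ethynyl]oxy}phenyl]methoxy}dimethylsilane F4, a capped ynol ether that should tolerate chromatography and storage.
- K2CO3 in MeOH removes the alkynyl silyl group just before use. Compound 16 is then extracted into PhCl and fed into step 10 as a solution, without being concentrated to dryness.

Step 12.
- Under base the ring B phenoxide sits ortho to the diaryl ether oxygen and may attack C2 of the ester-activated ring A. This would be a Smiles rearrangement, moving ring A from O1' to O6'.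
- The hydrogen-bonded salicylate hydroxyl may alkylate slowly, and forcing conditions may bring in alkylation of the benzylic alcohol or its lactonisation onto the ester.
- The fallback replaces phenoxide alkylation by a neutral Mitsunobu etherification with the benzylic alcohol masked. It sets out from 20 and comes back at 22.
- The primary alcohol of 20 is silylated selectively (TBSCl 1 equiv, imidazole, CH2Cl2, 0 °C, as in step 7). This gives methyl 2-[2-({[tert-butyl(dimethyl)silyl]oxy}methyl)-6-hydroxy-4-methoxyphenoxy]-6-hydroxy-4-methylbenzoate F5.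
- Both phenols are etherified with 3-methylbut-2-en-1-ol, PPh3 and DIAD in THF at 0 °C, where no free phenoxide persists. This gives methyl 2-[2-({[tert-butyl(dimethyl)silyl]oxy}methyl)-4-methoxy-6-(3-methylbut-2-enyloxy)phenoxy]-4-methyl-6-(3-methylbut-2-enyloxy)benzoate F6.
- TBAF in THF then releases 22.

**Further compounds**
F1 | step 10 | 1-bromo-3-(methoxymethoxy)-5-methylbenzene | COCOc1cc(C)cc(Br)c1
F2 | step 10 | methyl 2-bromo-6-(methoxymethoxy)-4-methylbenzoate | COC(=O)c1c(Br)cc(C)cc1OCOC
F3 | step 10 | methyl 2-[2-({[tert-butyl(dimethyl)silyl]oxy}methyl)-4-methoxy-6-(methoxymethoxy)phenoxy]-6-(methoxymethoxy)-4-methylbenzoate | COC(=O)c1c(OCOC)cc(C)cc1Oc1c(CO[Si](C)(C)C(C)(C)C)cc(OC)cc1OCOC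
F4 | step 9 | tert-butyl{[5-methoxy-3-(methoxymethoxy)-2-{[(trimethylsilyl)ethynyl]oxy}phenyl]methoxy}dimethylsilane | C[Si](C)(C)C#COc1c(CO[Si](C)(C)C(C)(C)C)cc(OC)cc1OCOC
F5 | step 12 | methyl 2-[2-({[tert-butyl(dimethyl)silyl]oxy}methyl)-6-hydroxy-4-methoxyphenoxy]-6-hydroxy-4-methylbenzoate | COC(=O)c1c(O)cc(C)cc1Oc1c(CO[Si](C)(C)C(C)(C)C)cc(OC)cc1O
F6 | step 12 | methyl 2-[2-({[tert-butyl(dimethyl)silyl]oxy}methyl)-4-methoxy-6-(3-methylbut-2-enyloxy)phenoxy]-4-methyl-6-(3-methylbut-2-enyloxy)benzoate | COC(=O)c1c(OCC=C(C)C)cc(C)cc1Oc1c(CO[Si](C)(C)C(C)(C)C)cc(OC)cc1OCC=C(C)C
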